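**Retrosynthetic overview**
1. The strategy rests on the single ring, a cyclohex-2-enone (C1 carbonyl, C2 methyl-bearing, C3, C4 carbinol, C5 chain-bearing, C6) with C4–OH and the C5–CH2 of the side chain cis. Cutting C2=C3 (retro-aldol condensation) leaves C3–C4–C5 as the CH2O–CH(O)–CH pattern of a 2,3-epoxy alcohol that must receive C6 at C5 anti to oxygen.
2. Key disconnection C5–C6: alkynylalane 9 opens the cis-epoxy alcohol 6 at the chain-bearing carbon with inversion to give diol 11. The but-1-ynyl group is the masked C6–C1(=O)–C2–CH3 unit.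
3. Epoxy alcohol 6 comes from asymmetric epoxidation of Z-allylic alcohol 5, made by semi-hydrogenation of enynol 4, itself from copper-catalysed coupling of geranylgeranyl bromide 2 with prop-2-yn-1-ol 3.
4. After the key step, a hydrosilylation tethered through the C4 oxygen, followed by oxidation, puts the carbonyl on C1. C3 is raised to the aldehyde and an aldol condensation from C2 to C3 closes the ring.
5. Ring order: oxirane formed (step 4) and opened (step 6); a transient oxasiline (step 7, destroyed in step 8); the cyclohexenone, the only ring of the target, last (step 11).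

Key step: step 6

Remark: "geranylgeranyl" means (2E,6E,10E)-3,7,11,15-tetramethylhexadeca-2,6,10,14-tetraen-1-yl, commercial geranylgeraniol is taken to be this all-E isomer, and ring atoms are numbered as in line 1.

**Route**

Step 1
Reactants: 1 (2E,6E,10E)-geranylgeraniol
Product: 2 (2E,6E,10E)-geranylgeranyl bromide
Conditions: PBr3 (0.4 equiv), Et2O, −10 → 0 °C; used crude
Reagents that add atoms: phosphorus tribromide, BrP(Br)Br
Why: Conversion of a primary allylic alcohol to the bromide through its phosphite ester (SN2) at low temperature should proceed without allylic transposition or loss of the 2E geometry.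

Step 2
Reactants: 2 (2E,6E,10E)-geranylgeranyl bromide; 3 prop-2-yn-1-ol
Product: 4 (5E,9E,13E)-6,10,14,18-tetramethylnonadeca-5,9,13,17-tetraen-2-yn-1-ol
Conditions: 3 (1.5 equiv), CuI (10 mol%), n-Bu4NBr (10 mol%), K2CO3 (2 equiv), DMF, rt
Reagents that add atoms: none
Why: Copper-catalysed coupling of a terminal alkyne with a primary allylic halide under carbonate conditions should join the copper acetylide of 3 to the unhindered CH2 terminus (SN2, since the SN2′ carbon is fully substituted), giving the skipped enyne with the E alkene and the free hydroxyl intact.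

Step 3
Reactants: 4 (5E,9E,13E)-6,10,14,18-tetramethylnonadeca-5,9,13,17-tetraen-2-yn-1-ol
Product: 5 (2Z,5E,9E,13E)-6,10,14,18-tetramethylnonadeca-2,5,9,13,17-pentaen-1-ol
Conditions: H2 (1 atm), Pd/CaCO3 poisoned with Pb(OAc)2 (Lindlar catalyst), quinoline, EtOAc, rt, stopped at one equivalent of H2
Reagents that add atoms: none
Why: Lindlar semi-hydrogenation adds hydrogen syn to the alkyne only, so the new alkene should be Z while the four trisubstituted alkenes are left alone.

Step 4
Reactants: 5 (2Z,5E,9E,13E)-6,10,14,18-tetramethylnonadeca-2,5,9,13,17-pentaen-1-ol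
Product: 6 [(2R,3S)-3-geranylgeranyloxiran-2-yl]methanol (cis-epoxide)
Conditions: Ti(OiPr)4 (20 mol%), D-(−)-diethyl tartrate (26 mol%), t-BuOOH (2 equiv, in isooctane), 4 Å MS, CH2Cl2, −20 °C
Reagents that add atoms: tert-butyl hydroperoxide, CC(C)(C)OO
Why: Katsuki–Sharpless asymmetric epoxidation touches only the alkene of the titanium-bound allylic alkoxide, the D-(−)-tartrate ligand directs oxygen to the face that gives 2R (future C4), and the Z geometry makes the oxirane cis (2R,3S); this reagent-controlled step alone fixes the absolute configuration of the route, and Z-allylic alcohols being the slow substrate class, a long reaction time at low temperature is planned.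

Step 5
Reactants: 7 but-1-yne
Product: 9 diethyl(but-1-yn-1-yl)aluminium, via lithium but-1-ynide 8 (not isolated)
Conditions: n-BuLi (1.0 equiv), toluene/hexane, −78 → 0 °C; Et2AlCl (1.0 equiv), 0 °C → rt; the suspension is used directly in step 6
Reagents that add atoms: diethylaluminium chloride, CC[Al](Cl)CC; n-butyllithium, [Li]CCCC (its lithium is carried only by intermediate 8)
Why: Deprotonation of the terminal alkyne and lithium-to-aluminium transmetallation with precipitation of LiCl is the standard preparation of a dialkyl(alkynyl)alane.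

Step 6
Reactants: 6 [(2R,3S)-3-geranylgeranyloxiran-2-yl]methanol; 9 diethyl(but-1-yn-1-yl)aluminium
Product: 11 (2S,3S)-3-geranylgeranylhept-4-yne-1,2-diol, via aluminium alkoxide 10 (not isolated)
Conditions: 9 (3.5 equiv), toluene/hexane, 0 °C → rt; then aq. KNaC4H4O6, 0 °C
Reagents that add atoms: none
Why: The hydroxyl of 6 first consumes one Al–ethyl bond (loss of ethane) to give the aluminium alkoxide 10, in which aluminium bound to the C1 oxygen also coordinates the oxirane oxygen, and a but-1-ynyl group is then transferred from aluminium (of the same aggregate or of a further molecule of 9) to the oxirane carbon bearing the geranylgeranyl CH2, from the side opposite the breaking C–O bond (SN2-type opening with inversion). The closest known reaction type is the C3-selective opening of 2,3-epoxy alcohols from asymmetric epoxidation by dialkyl(alkynyl)alanes, which gives 3-alkynyl-1,2-diols. No ring is closed: the oxirane is opened and the only new skeletal bond is C5–C6 (ring numbering). The new stereocentre C5 (3S in 11) is set by substrate control, because inversion at the oxirane carbon of the cis-epoxide places the alkynyl carbon anti to the C4 oxygen, the arrangement that becomes cis C4–OH/C5–CH2 once C6 and C3 are joined in the ring, while C4 (2S in 11) keeps the configuration set in step 4. The step needs attack at the distal oxirane carbon rather than at the carbon next to the CH2O group, and transfer of alkynyl rather than ethyl; the first is secured by activation from the alkoxide-bound aluminium and by inductive deactivation of the proximal carbon by its adjacent C–O bond, the second by the much higher transfer aptitude of the sp-carbon ligand. The four trisubstituted alkenes offer no Lewis-basic site and should be inert to the alane at or below room temperature.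

Step 7
Reactants: 11 (2S,3S)-3-geranylgeranylhept-4-yne-1,2-diol
Product: 13 (5S,6S)-6-[(dimethylsilyloxy)methyl]-3-ethyl-2,2-dimethyl-5-geranylgeranyl-5,6-dihydro-2H-1,2-oxasiline, via bis(dimethylsilyl) ether 12 (not isolated)
Conditions: (HMe2Si)2NH (neat), 50 °C, then evaporate; [Cp*Ru(MeCN)3]PF6 (3 mol%), CH2Cl2, 0 °C → rt; crude 13 taken on
Reagents that add atoms: 1,1,3,3-tetramethyldisilazane, C[SiH](C)N[SiH](C)C
Why: Silylation of both hydroxyls followed by ruthenium-catalysed intramolecular trans-hydrosilylation of the alkyne, a known endo-dig closure of homopropargylic silyl ethers, should deliver the silicon tethered to the C4 oxygen to the distal alkyne carbon (6-endo-dig, future C1) without touching the trisubstituted alkenes or either stereocentre, and a 7-endo closure from the primary O-silane would put silicon on the same carbon and converge in step 8.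

Step 8
Reactants: 13 (5S,6S)-6-[(dimethylsilyloxy)methyl]-3-ethyl-2,2-dimethyl-5-geranylgeranyl-5,6-dihydro-2H-1,2-oxasiline
Product: 14 (5S,6S)-6,7-dihydroxy-5-geranylgeranylheptan-3-one
Conditions: KF, KHCO3, 30% aq. H2O2, THF/MeOH (1:1), rt
Reagents that add atoms: hydrogen peroxide, OO
Why: Tamao–Fleming oxidation replaces the alkenyl C–Si bond by C–O and hydrolyses all Si–O bonds, so the enol formed tautomerises to the C1 ketone and steps 7 and 8 together amount to a hydration of the alkyne directed to the carbon remote from C5.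

Step 9
Reactants: 14 (5S,6S)-6,7-dihydroxy-5-geranylgeranylheptan-3-one
Product: 15 (5S,6S)-5-geranylgeranyl-6,7-bis(triethylsilyloxy)heptan-3-one
Conditions: Et3SiCl (2.6 equiv), imidazole (4 equiv), DMAP (cat.), CH2Cl2, 0 °C → rt
Reagents that add atoms: chlorotriethylsilane, CC[Si](Cl)(CC)CC
Why: Standard silyl ether formation protects both hydroxyls without enolising the ketone, so that the aldehyde made next carries a silyloxy and not a free hydroxyl group at C4.

Step 10
Reactants: 15 (5S,6S)-5-geranylgeranyl-6,7-bis(triethylsilyloxy)heptan-3-one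
Product: 16 (2S,3S)-3-geranylgeranyl-5-oxo-2-(triethylsilyloxy)heptanal
Conditions: (COCl)2 (4 equiv), DMSO (8 equiv), CH2Cl2, −78 → −35 °C; then Et3N, −78 → 0 °C; used crude
Reagents that add atoms: none
Why: Under Swern conditions the chlorodimethylsulfonium salt cleaves the less hindered primary triethylsilyl ether in preference to the secondary one and the resulting alkoxysulfonium ion collapses to the aldehyde on addition of base, a known one-flask oxidative desilylation that should leave the ketone, the alkenes and both stereocentres unchanged at low temperature.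

Step 11
Reactants: 16 (2S,3S)-3-geranylgeranyl-5-oxo-2-(triethylsilyloxy)heptanal
Product: 18 (4S,5S)-2-methyl-5-geranylgeranyl-4-(triethylsilyloxy)cyclohex-2-en-1-one, via aldol adduct 17 (not isolated)
Conditions: Bn2NH·CF3CO2H (0.3 equiv), toluene, rt → 45 °C
Reagents that add atoms: none
Why: Intramolecular aldol condensation in the 6-(enolexo)-exo-trig mode: of the two ketone enols only the one toward the ethyl group (C2) can reach the aldehyde carbon C3 through a six-membered transition state, and loss of water from adduct 17 gives the conjugated 2-methyl enone, while C4 and C5, which take no part in bond formation, should keep their cis relationship under the weakly acidic ammonium salt.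

Step 12
Reactants: 18 (4S,5S)-2-methyl-5-geranylgeranyl-4-(triethylsilyloxy)cyclohex-2-en-1-one
Product: 19 (4S,5S)-4-hydroxy-2-methyl-5-geranylgeranylcyclohex-2-en-1-one (target)
Conditions: HF·pyridine, pyridine, THF, 0 °C → rt
Reagents that add atoms: none
Why: Buffered fluoride cleavage of the secondary silyl ether should free the C4 hydroxyl without exposing the γ-hydroxy enone or the polyene to strong acid or base.

**Compound list**
1 | (2E,6E,10E)-geranylgeraniol | CC(C)=CCC/C(C)=C/CC/C(C)=C/CC/C(C)=C/CO | starting material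
2 | (2E,6E,10E)-geranylgeranyl bromide | CC(C)=CCC/C(C)=C/CC/C(C)=C/CC/C(C)=C/CBr | intermediate
3 | prop-2-yn-1-ol | OCC#C | starting material
4 | (5E,9E,13E)-6,10,14,18-tetramethylnonadeca-5,9,13,17-tetraen-2-yn-1-ol | OCC#CC/C=C(C)/CC/C=C(C)/CC/C=C(C)/CCC=C(C)C | intermediate
5 | (2Z,5E,9E,13E)-6,10,14,18-tetramethylnonadeca-2,5,9,13,17-pentaen-1-ol | OC/C=C\C/C=C(C)/CC/C=C(C)/CC/C=C(C)/CCC=C(C)C | intermediate
6 | [(2R,3S)-3-geranylgeranyloxiran-2-yl]methanol (cis) | OC[C@H]1O[C@H]1C/C=C(C)/CC/C=C(C)/CC/C=C(C)/CCC=C(C)C | intermediate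
7 | but-1-yne | CCC#C | starting material
8 | lithium but-1-ynide | [Li]C#CCC | intermediate
9 | diethyl(but-1-yn-1-yl)aluminium | CCC#C[Al](CC)CC | intermediate
10 | (but-1-ynyl)(ethyl)aluminium alkoxide of 6 | CCC#C[Al](CC)OC[C@H]1O[C@H]1C/C=C(C)/CC/C=C(C)/CC/C=C(C)/CCC=C(C)C | intermediate
11 | (2S,3S)-3-geranylgeranylhept-4-yne-1,2-diol | OC[C@@H](O)[C@H](C#CCC)C/C=C(C)/CC/C=C(C)/CC/C=C(C)/CCC=C(C)C | intermediate
12 | (2S,3S)-1,2-bis(dimethylsilyloxy)-3-geranylgeranylhept-4-yne | C[SiH](C)OC[C@@H](O[SiH](C)C)[C@H](C#CCC)C/C=C(C)/CC/C=C(C)/CC/C=C(C)/CCC=C(C)C | intermediate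
13 | (5S,6S)-6-[(dimethylsilyloxy)methyl]-3-ethyl-2,2-dimethyl-5-geranylgeranyl-5,6-dihydro-2H-1,2-oxasiline | C[SiH](C)OC[C@H]1O[Si](C)(C)C(CC)=C[C@@H]1C/C=C(C)/CC/C=C(C)/CC/C=C(C)/CCC=C(C)C | intermediate
14 | (5S,6S)-6,7-dihydroxy-5-geranylgeranylheptan-3-one | OC[C@@H](O)[C@H](CC(=O)CC)C/C=C(C)/CC/C=C(C)/CC/C=C(C)/CCC=C(C)C | intermediate
15 | (5S,6S)-5-geranylgeranyl-6,7-bis(triethylsilyloxy)heptan-3-one | CC[Si](CC)(CC)OC[C@@H](O[Si](CC)(CC)CC)[C@H](CC(=O)CC)C/C=C(C)/CC/C=C(C)/CC/C=C(C)/CCC=C(C)C | intermediate
16 | (2S,3S)-3-geranylgeranyl-5-oxo-2-(triethylsilyloxy)heptanal | O=C[C@@H](O[Si](CC)(CC)CC)[C@H](CC(=O)CC)C/C=C(C)/CC/C=C(C)/CC/C=C(C)/CCC=C(C)C | intermediate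
17 | (4S,5S)-3-hydroxy-2-methyl-5-geranylgeranyl-4-(triethylsilyloxy)cyclohexan-1-one (C2/C3 epimers) | CC(C)=CCC/C(C)=C/CC/C(C)=C/CC/C(C)=C/C[C@H]1CC(=O)C(C)C(O)[C@H]1O[Si](CC)(CC)CC | intermediate
18 | (4S,5S)-2-methyl-5-geranylgeranyl-4-(triethylsilyloxy)cyclohex-2-en-1-one | CC(C)=CCC/C(C)=C/CC/C(C)=C/CC/C(C)=C/C[C@H]1CC(=O)C(C)=C[C@H]1O[Si](CC)(CC)CC | intermediate
19 | (4S,5S)-4-hydroxy-2-methyl-5-geranylgeranylcyclohex-2-en-1-one | CC(C)=CCC/C(C)=C/CC/C(C)=C/CC/C(C)=C/C[C@H]1CC(=O)C(C)=C[C@H]1O | target

**Step count**
Total: 12 steps. Longest linear sequence: 11 steps (1 to 19 through steps 1–4 and 6–12); step 5 is a one-step side branch that makes 9.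

**Steps most likely to fail**

Step 11. Enolisation or enamine formation at the aldehyde α-carbon (C4) may compete with ring closure and erode the cis C4/C5 relationship, and γ-deprotonation of the product enone may expel the silyloxy group and lead on to an aromatic ring. The fallback sets out from 15 and comes back at 18, forming the ring with C3 as a saturated carbon so that no enolisable carbonyl ever sits next to C4. The primary silyl ether of 15 is removed selectively (HF·pyridine, pyridine, THF, −10 °C) to give (5S,6S)-7-hydroxy-5-geranylgeranyl-6-(triethylsilyloxy)heptan-3-one F1. Iodination (I2, PPh3, imidazole, CH2Cl2, 0 °C) gives (5S,6S)-7-iodo-5-geranylgeranyl-6-(triethylsilyloxy)heptan-3-one F2. Treatment with KN(SiMe3)2 in THF (−78 → 0 °C) closes the ring by intramolecular enolate C-alkylation (6-(enolexo)-exo-tet; only the C2 enolate can reach C3), giving (4R,5S)-2-methyl-5-geranylgeranyl-4-(triethylsilyloxy)cyclohexan-1-one F3. Equilibrating silylation (Me3SiCl, NaI, Et3N, MeCN) gives the more substituted enol ether (4R,5S)-2-methyl-5-geranylgeranyl-4-(triethylsilyloxy)-1-(trimethylsilyloxy)cyclohex-1-ene F4, and Saegusa–Ito dehydrogenation with Pd(OAc)2 in MeCN introduces the C2=C3 double bond and arrives at 18.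

Step 7. The ruthenium catalyst may be diverted by the 1,5-relationship between the alkyne and the nearest chain alkene, the second Si–H may add intermolecularly, or protodesilylation may compete with oxidation in step 8. The fallback sets out from 11 and comes back at 15, replacing tethered delivery by steric control. Both hydroxyls of 11 are silylated (Et3SiCl, imidazole, CH2Cl2) to give (2S,3S)-3-geranylgeranyl-1,2-bis(triethylsilyloxy)hept-4-yne F5. Hydroboration with dicyclohexylborane (THF, 0 °C) should place boron on the less hindered alkyne carbon, the one flanked by the ethyl group and remote from the branched C5, giving the (Z)-5-(dicyclohexylboryl)hept-4-ene bis(triethylsilyl) ether F6, which is not isolated. Oxidation with NaBO3·4H2O (THF/H2O, rt) then gives 15 directly; trisubstituted alkenes react far more slowly than alkynes with this dialkylborane.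

Step 6. Attack may occur at the oxirane carbon next to the CH2O group (leading to a 1,3-diol), ethyl may be transferred in place of alkynyl, or the Lewis acid may induce epoxide migration before the C–C bond forms. The fallback sets out from 6 and comes back at 11, replacing alkoxide-directed delivery by steric and inductive shielding. Compound 6 is silylated (t-BuPh2SiCl, imidazole, DMF) to give tert-butyl{[(2R,3S)-3-geranylgeranyloxiran-2-yl]methoxy}diphenylsilane F7. Lithium but-1-ynide 8 with BF3·OEt2 in THF at −78 °C should open the oxirane at the carbon remote from the bulky silyloxymethyl group, again with inversion, giving (2S,3S)-1-(tert-butyldiphenylsilyloxy)-3-geranylgeranylhept-4-yn-2-ol F8. n-Bu4NF in THF removes the silyl group and returns 11.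

**Further compounds**
F1 | step 11 | (5S,6S)-7-hydroxy-5-geranylgeranyl-6-(triethylsilyloxy)heptan-3-one | OC[C@@H](O[Si](CC)(CC)CC)[C@H](CC(=O)CC)C/C=C(C)/CC/C=C(C)/CC/C=C(C)/CCC=C(C)C
F2 | step 11 | (5S,6S)-7-iodo-5-geranylgeranyl-6-(triethylsilyloxy)heptan-3-one | IC[C@@H](O[Si](CC)(CC)CC)[C@H](CC(=O)CC)C/C=C(C)/CC/C=C(C)/CC/C=C(C)/CCC=C(C)C
F3 | step 11 | (4R,5S)-2-methyl-5-geranylgeranyl-4-(triethylsilyloxy)cyclohexan-1-one (C2 epimers) | CC(C)=CCC/C(C)=C/CC/C(C)=C/CC/C(C)=C/C[C@H]1CC(=O)C(C)C[C@H]1O[Si](CC)(CC)CC
F4 | step 11 | (4R,5S)-2-methyl-5-geranylgeranyl-4-(triethylsilyloxy)-1-(trimethylsilyloxy)cyclohex-1-ene | CC(C)=CCC/C(C)=C/CC/C(C)=C/CC/C(C)=C/C[C@H]1CC(O[Si](C)(C)C)=C(C)C[C@H]1O[Si](CC)(CC)CC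
F5 | step 7 | (2S,3S)-3-geranylgeranyl-1,2-bis(triethylsilyloxy)hept-4-yne | CC[Si](CC)(CC)OC[C@@H](O[Si](CC)(CC)CC)[C@H](C#CCC)C/C=C(C)/CC/C=C(C)/CC/C=C(C)/CCC=C(C)C
F6 | step 7 | (Z)-5-(dicyclohexylboryl)hept-4-ene bis(triethylsilyl) ether from F5 (syn H–B adduct) | CC[Si](CC)(CC)OC[C@@H](O[Si](CC)(CC)CC)[C@H](/C=C(/B(C1CCCCC1)C1CCCCC1)CC)C/C=C(C)/CC/C=C(C)/CC/C=C(C)/CCC=C(C)C
F7 | step 6 | tert-butyl{[(2R,3S)-3-geranylgeranyloxiran-2-yl]methoxy}diphenylsilane | CC(C)(C)[Si](OC[C@H]1O[C@H]1C/C=C(C)/CC/C=C(C)/CC/C=C(C)/CCC=C(C)C)(c1ccccc1)c1ccccc1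
F8 | step 6 | (2S,3S)-1-(tert-butyldiphenylsilyloxy)-3-geranylgeranylhept-4-yn-2-ol | CC(C)(C)[Si](OC[C@@H](O)[C@H](C#CCC)C/C=C(C)/CC/C=C(C)/CC/C=C(C)/CCC=C(C)C)(c1ccccc1)c1ccccc1
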